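**Retrosynthetic overview**
- The (E)-C1'=C2' alkene is cut by Ru cross-metathesis into a 6-vinyl-5-tigloyloxy lactone and (3S,4S)-3,4-diacetoxypent-1-ene; this fragment union is the last step.
- The lactone, the only ring, comes from ring-closing metathesis of the mixed acrylate/tiglate diester of (3S,4S)-hexa-1,5-diene-3,4-diol.
- The C5–C6 bond, both ring stereocentres and the tiglate come from one Cr-catalysed asymmetric γ-(tigloyloxy)allylation of acrolein, using a reagent made from acrolein and tigloyl chloride.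
- The side-chain stereocentres C3'/C4' come from a Brown (Z)-γ-alkoxyallylboration of acetaldehyde, followed by exchange of methoxymethyl (MOM) for acetate.
- Ring order: one ring only, closed in step 4, before the union in step 8.

Assumption: the (E)-2-methylbut-2-enoate in the SMILES is read as tiglate, and allyl methoxymethyl ether, tigloyl chloride, (R,R)-(salen)CrCl and (+)-Ipc2BOMe are taken as purchasable.

**Route**

Step 1
Reactants: 1 acrolein; 2 tigloyl chloride
Product: 3 3-chloroprop-1-en-1-yl (E)-2-methylbut-2-enoate (E/Z mixture at the enol ester C=C)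
Conditions: ZnCl2 (2 mol %), CH2Cl2, −20 → 0 °C
Reagents that add atoms: none
Why: Lewis-acid-catalysed 1,4-addition of an acyl chloride across acrolein (O-acylation of the ZnCl2-activated carbonyl, chloride delivery to the β-carbon), the standard entry to 3-halopropenyl esters; no stereocentre is formed and the E/Z mixture is used as such because both isomers give the same allylchromium species in step 2.

Step 2
Reactants: 1 acrolein; 3 3-chloroprop-1-en-1-yl (E)-2-methylbut-2-enoate
Product: 5 (3S,4S)-4-hydroxyhexa-1,5-dien-3-yl (E)-2-methylbut-2-enoate, via trimethylsilyl ether 4 (not isolated)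
Conditions: (R,R)-(salen)CrCl [salen = N,N'-bis(3,5-di-tert-butylsalicylidene)cyclohexane-1,2-diaminate] (10 mol %), Mn powder (3 equiv), Me3SiCl (1.5 equiv), MeCN, 0 °C → rt; then 1 M HCl, THF, 0 °C
Reagents that add atoms: none
Why: Proposed new method: a (salen)Cr-catalysed Nozaki–Hiyama-type γ-(acyloxy)allylation run with a reagent that carries the target's own tiglate and with acrolein as acceptor, neither of which has been shown; Mn reduces (R,R)-(salen)CrCl to divalent chromium, two of which convert the allylic chloride of 3 into a 3-(tigloyloxy)allyl complex of trivalent chromium that is held Z by carbonyl-to-chromium chelation and adds through its oxygen-bearing γ-carbon to the coordinated aldehyde in a closed six-membered transition state (1,2-addition, syn) on the face left open by the salen ligand, so that one C–C bond formation sets both lactone stereocentres as (3S,4S), and Me3SiCl silylates the chromium alkoxide to 4 to turn the metal over; the closest known reaction is the (salen)Cr/Mn/Me3SiCl-catalysed syn-selective addition of 3-chloropropenyl pivalate to aldehydes, from which the facial sense of the (R,R)-ligand is extrapolated (to be checked by Mosher analysis, with the (S,S)-ligand used if it is reversed), and a 1,2-tigloyl shift in 5 is harmless because it regenerates 5 (C2-symmetric diol core).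

Step 3
Reactants: 5 (3S,4S)-4-hydroxyhexa-1,5-dien-3-yl (E)-2-methylbut-2-enoate; 6 acryloyl chloride
Product: 7 (3S,4S)-4-(acryloyloxy)hexa-1,5-dien-3-yl (E)-2-methylbut-2-enoate
Conditions: iPr2NEt, CH2Cl2, −78 → 0 °C
Reagents that add atoms: none
Why: O-acylation of the secondary alcohol by an acid chloride with a hindered amine base; no stereocentre is touched and, because the diol core is C2-symmetric, the mixed diester is the same compound whichever oxygen carries which acyl group.

Step 4
Reactants: 7 (3S,4S)-4-(acryloyloxy)hexa-1,5-dien-3-yl (E)-2-methylbut-2-enoate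
Product: 8 (5S,6S)-5-[(E)-2-methylbut-2-enoyloxy]-6-vinyl-5,6-dihydro-2H-pyran-2-one
Conditions: second-generation Grubbs catalyst (H2IMes)(PCy3)Cl2Ru=CHPh (5 mol %), CH2Cl2 (0.005 M), 40 °C
Reagents that add atoms: none
Why: Ring-closing olefin metathesis in which the Ru alkylidene loads on a terminal vinyl group and closes onto the acrylate to give the six-membered α,β-unsaturated δ-lactone in preference to the more strained butenolide (ring-size-selective RCM); the trisubstituted tiglate alkene is inert and both stereocentres are carried through unchanged.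

Step 5
Reactants: 9 allyl methoxymethyl ether; 10 acetaldehyde
Product: 15 (2S,3S)-3-(methoxymethoxy)pent-4-en-2-ol, via allyllithium 11 (not isolated), via lithium borate 12 (not isolated), via allylborane 13 (not isolated), via borinate ester 14 (not isolated)
Conditions: sec-BuLi, THF, −78 °C; (+)-Ipc2BOMe (Ipc = isopinocampheyl, from (−)-α-pinene); BF3·OEt2; then 10, −78 °C → rt; NaOH, H2O2
Reagents that add atoms: none
Why: Brown asymmetric (Z)-γ-alkoxyallylboration, in which kinetic deprotonation gives the oxygen-chelated Z-allyl anion, boron transfer and removal of methoxide by BF3 give the Z-allylborane, and this adds to acetaldehyde through a chair Zimmerman–Traxler transition state (Z geometry gives syn) on the face dictated by the isopinocampheyl groups, setting (2S,3S).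

Step 6
Reactants: 15 (2S,3S)-3-(methoxymethoxy)pent-4-en-2-ol
Product: 16 (3S,4S)-pent-1-ene-3,4-diol
Conditions: ZnBr2, n-PrSH, CH2Cl2, 0 °C → rt
Reagents that add atoms: none
Why: Lewis acid/thiol cleavage of the methoxymethyl acetal, in which ZnBr2 activates the acetal and the thiol captures the CH2OMe unit so that no cyclic formal forms with the neighbouring hydroxyl; the stereocentres are not touched (the volatile diol is not taken to dryness).

Step 7
Reactants: 16 (3S,4S)-pent-1-ene-3,4-diol
Product: 17 (3S,4S)-pent-1-ene-3,4-diyl diacetate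
Conditions: Ac2O, pyridine, DMAP (cat.), CH2Cl2, 0 °C → rt
Reagents that add atoms: acetic anhydride CC(=O)OC(C)=O
Why: DMAP-catalysed acetylation (nucleophilic acyl transfer) of both secondary alcohols with retention at carbon.

Step 8
Reactants: 8 (5S,6S)-5-[(E)-2-methylbut-2-enoyloxy]-6-vinyl-5,6-dihydro-2H-pyran-2-one; 17 (3S,4S)-pent-1-ene-3,4-diyl diacetate
Product: 18 (5S,6S)-6-[(1E,3S,4S)-3,4-diacetoxypent-1-en-1-yl]-5-[(E)-2-methylbut-2-enoyloxy]-5,6-dihydro-2H-pyran-2-one
Conditions: second-generation Hoveyda–Grubbs catalyst (H2IMes)Cl2Ru=CH(C6H4-2-OiPr) (10 mol %), 17 (3 equiv), CH2Cl2, 40 °C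
Reagents that add atoms: none
Why: Olefin cross-metathesis between two allylically oxygenated terminal alkenes that both homodimerise slowly, so an excess of the cheaper partner drives the cross product; the new 1,2-disubstituted alkene forms under thermodynamic control as the E isomer, the conjugated lactone and tiglate alkenes do not react, and no stereocentre is touched.

**Compound list**

1 | acrolein (prop-2-enal) | C=CC=O | starting material
2 | tigloyl chloride [(E)-2-methylbut-2-enoyl chloride] | C/C=C(\C)C(Cl)=O | starting material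
3 | 3-chloroprop-1-en-1-yl (E)-2-methylbut-2-enoate (E/Z mixture at the enol ester alkene) | C/C=C(\C)C(=O)OC=CCCl | intermediate
4 | (3S,4S)-4-(trimethylsilyloxy)hexa-1,5-dien-3-yl (E)-2-methylbut-2-enoate (not isolated) | C/C=C(\C)C(=O)O[C@@H](C=C)[C@@H](O[Si](C)(C)C)C=C | intermediate
5 | (3S,4S)-4-hydroxyhexa-1,5-dien-3-yl (E)-2-methylbut-2-enoate | C/C=C(\C)C(=O)O[C@@H](C=C)[C@@H](O)C=C | intermediate
6 | acryloyl chloride | C=CC(Cl)=O | starting material
7 | (3S,4S)-4-(acryloyloxy)hexa-1,5-dien-3-yl (E)-2-methylbut-2-enoate | C/C=C(\C)C(=O)O[C@@H](C=C)[C@@H](OC(=O)C=C)C=C | intermediate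
8 | (5S,6S)-5-[(E)-2-methylbut-2-enoyloxy]-6-vinyl-5,6-dihydro-2H-pyran-2-one | C/C=C(\C)C(=O)O[C@H]1C=CC(=O)O[C@H]1C=C | intermediate
9 | allyl methoxymethyl ether [3-(methoxymethoxy)prop-1-ene] | C=CCOCOC | starting material
10 | acetaldehyde | CC=O | starting material
11 | [(Z)-3-(methoxymethoxy)allyl]lithium (not isolated) | COCO/C=C\C[Li] | intermediate
12 | lithium [(Z)-3-(methoxymethoxy)allyl](methoxy)bis(isopinocampheyl)borate, Ipc groups from (−)-α-pinene (not isolated) | [Li+].COCO/C=C\C[B-](OC)([C@H]1C[C@H]2C[C@@H]([C@@H]1C)C2(C)C)[C@H]1C[C@H]2C[C@@H]([C@@H]1C)C2(C)C | intermediate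
13 | [(Z)-3-(methoxymethoxy)allyl]bis(isopinocampheyl)borane, Ipc groups from (−)-α-pinene (not isolated) | COCO/C=C\CB([C@H]1C[C@H]2C[C@@H]([C@@H]1C)C2(C)C)[C@H]1C[C@H]2C[C@@H]([C@@H]1C)C2(C)C | intermediate
14 | (2S,3S)-3-(methoxymethoxy)pent-4-en-2-yl bis(isopinocampheyl)borinate (not isolated) | C=C[C@H](OCOC)[C@H](C)OB([C@H]1C[C@H]2C[C@@H]([C@@H]1C)C2(C)C)[C@H]1C[C@H]2C[C@@H]([C@@H]1C)C2(C)C | intermediate
15 | (2S,3S)-3-(methoxymethoxy)pent-4-en-2-ol | C=C[C@H](OCOC)[C@H](C)O | intermediate
16 | (3S,4S)-pent-1-ene-3,4-diol | C=C[C@H](O)[C@H](C)O | intermediate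
17 | (3S,4S)-pent-1-ene-3,4-diyl diacetate | C=C[C@H](OC(C)=O)[C@H](C)OC(C)=O | intermediate
18 | (5S,6S)-6-[(1E,3S,4S)-3,4-diacetoxypent-1-en-1-yl]-5-[(E)-2-methylbut-2-enoyloxy]-5,6-dihydro-2H-pyran-2-one | C/C=C(\C)C(=O)O[C@H]1C=CC(=O)O[C@H]1/C=C/[C@H](OC(C)=O)[C@H](C)OC(C)=O | target

**Step count and risks**

Total steps: 8. Longest linear sequence: 5 (steps 1, 2, 3, 4, 8); the side-chain branch is 4 (steps 5, 6, 7, 8).

Most likely to fail:

1. Step 2 (the proposed new step). Risks are acrolein oligomerisation under Mn/Me3SiCl, modest syn:anti ratio or ee, and an unverified facial sense. The fallback uses known chemistry only, sets out from 1 and 13 (made from 9 exactly as in step 5) and comes back at 5. Acrolein 1 is added to allylborane 13 at −78 °C, and the resulting borinate ester F1 is oxidised with NaOH/H2O2 to (3S,4S)-4-(methoxymethoxy)hexa-1,5-dien-3-ol F2. This alcohol is acylated with tigloyl chloride 2 (pyridine, DMAP, CH2Cl2) to the MOM-protected tiglate F3. ZnBr2/n-PrSH in CH2Cl2 at 0 °C then removes the methoxymethyl group and gives 5.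

2. Step 4. The risk is that the acrylate closes onto the vinyl group on its own carbon (butenolide) or that the spare vinyl group oligomerises. The fallback reverses the order of the two metatheses so that the ring closure has only one terminal alkene available; it sets out from 5 and 17 and comes back at 18. Alcohol 5 and 17 (3 equiv) are cross-metathesised with the second-generation Hoveyda–Grubbs catalyst (H2IMes)Cl2Ru=CH(C6H4-2-OiPr) in CH2Cl2 at 40 °C. The vinyl group next to the free hydroxyl is the more reactive one, so this gives (3S,4S,5E,7S,8S)-7,8-diacetoxy-4-hydroxynona-1,5-dien-3-yl tiglate F4. Acylation with 6 (iPr2NEt, CH2Cl2, −78 °C, cold enough to outrun the tigloyl shift, which is no longer degenerate here) gives the acrylate F5. Ring closure with the second-generation Grubbs catalyst (H2IMes)(PCy3)Cl2Ru=CHPh gives 18.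

3. Step 8. The risk is low conversion, because both alkenes carry an allylic ester and the lactone partner is hindered by the neighbouring tiglate. The fallback builds the C5–C6 bond on the side chain instead of joining two hindered alkenes; it sets out from 17 and 13 and comes back at 18. Diacetate 17 undergoes cross-metathesis with excess crotonaldehyde (C/C=C/C=O), an easy partner, under the same Hoveyda–Grubbs catalyst to give (2E,4S,5S)-4,5-diacetoxyhex-2-enal F6. Addition of F6 to allylborane 13 at −78 °C gives the borinate ester F7, which is worked up with pH 7 buffer/H2O2 (to spare the acetates) to the syn MOM-protected alcohol F8. Acylation with 6 (iPr2NEt, CH2Cl2) gives the acrylate F9, and ring-closing metathesis with the second-generation Grubbs catalyst (H2IMes)(PCy3)Cl2Ru=CHPh gives the MOM-protected lactone F10. Me2BBr in CH2Cl2 at −78 °C followed by NaHCO3 (thiol-free, to avoid conjugate addition) gives the 5-hydroxy lactone F11. Acylation with tigloyl chloride 2 (pyridine, DMAP, CH2Cl2, 0 °C) gives 18.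

**Further compounds**

F1 | step 2 | (3S,4S)-4-(methoxymethoxy)hexa-1,5-dien-3-yl bis(isopinocampheyl)borinate | C=C[C@H](OCOC)[C@@H](OB([C@H]1C[C@H]2C[C@@H]([C@@H]1C)C2(C)C)[C@H]1C[C@H]2C[C@@H]([C@@H]1C)C2(C)C)C=C
F2 | step 2 | (3S,4S)-4-(methoxymethoxy)hexa-1,5-dien-3-ol | C=C[C@H](OCOC)[C@@H](O)C=C
F3 | step 2 | (3S,4S)-4-(methoxymethoxy)hexa-1,5-dien-3-yl (E)-2-methylbut-2-enoate | C/C=C(\C)C(=O)O[C@@H](C=C)[C@@H](OCOC)C=C
F4 | step 4 | (3S,4S,5E,7S,8S)-7,8-diacetoxy-4-hydroxynona-1,5-dien-3-yl (E)-2-methylbut-2-enoate | C/C=C(\C)C(=O)O[C@@H](C=C)[C@@H](O)/C=C/[C@H](OC(C)=O)[C@H](C)OC(C)=O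
F5 | step 4 | (3S,4S,5E,7S,8S)-7,8-diacetoxy-4-(acryloyloxy)nona-1,5-dien-3-yl (E)-2-methylbut-2-enoate | C/C=C(\C)C(=O)O[C@@H](C=C)[C@@H](OC(=O)C=C)/C=C/[C@H](OC(C)=O)[C@H](C)OC(C)=O
F6 | step 8 | (2E,4S,5S)-4,5-diacetoxyhex-2-enal | O=C/C=C/[C@H](OC(C)=O)[C@H](C)OC(C)=O
F7 | step 8 | (3S,4S,5E,7S,8S)-7,8-diacetoxy-3-(methoxymethoxy)nona-1,5-dien-4-yl bis(isopinocampheyl)borinate | C=C[C@H](OCOC)[C@@H](OB([C@H]1C[C@H]2C[C@@H]([C@@H]1C)C2(C)C)[C@H]1C[C@H]2C[C@@H]([C@@H]1C)C2(C)C)/C=C/[C@H](OC(C)=O)[C@H](C)OC(C)=O
F8 | step 8 | (3S,4S,5E,7S,8S)-4-hydroxy-3-(methoxymethoxy)nona-1,5-diene-7,8-diyl diacetate | C=C[C@H](OCOC)[C@@H](O)/C=C/[C@H](OC(C)=O)[C@H](C)OC(C)=O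
F9 | step 8 | (3S,4S,5E,7S,8S)-4-(acryloyloxy)-3-(methoxymethoxy)nona-1,5-diene-7,8-diyl diacetate | C=C[C@H](OCOC)[C@@H](OC(=O)C=C)/C=C/[C@H](OC(C)=O)[C@H](C)OC(C)=O
F10 | step 8 | (5S,6S)-6-[(1E,3S,4S)-3,4-diacetoxypent-1-en-1-yl]-5-(methoxymethoxy)-5,6-dihydro-2H-pyran-2-one | COCO[C@H]1C=CC(=O)O[C@H]1/C=C/[C@H](OC(C)=O)[C@H](C)OC(C)=O
F11 | step 8 | (5S,6S)-6-[(1E,3S,4S)-3,4-diacetoxypent-1-en-1-yl]-5-hydroxy-5,6-dihydro-2H-pyran-2-one | O[C@H]1C=CC(=O)O[C@H]1/C=C/[C@H](OC(C)=O)[C@H](C)OC(C)=O
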